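The synthesis rests on cutting the aryl–carbonyl bond C4–C4a of ring C. An (S)-3-aryl-3-aryloxypropanoyl chloride, in which silyl ethers mask the three phenols and bromine atoms occupy C8 and C3', is closed by one intramolecular Friedel–Crafts acylation that forms ring C without touching C2. The step exploits C4a of ring A: it lies ortho to the ether oxygen O1 and para to the C7 oxygen, while C8, the only other carbon ortho to O1, is blocked by bromine. The two bromines later become both prenyl groups in a single double Stille coupling, so no acid-sensitive prenyl group meets the Lewis acid.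

Key step: step 6

Assumption: (R)-TRIP is taken to direct allyl transfer to the Re face of aldehyde 3, as it does with benzaldehyde, giving the (R)-carbinol; if the sense were opposite, the (S)-acid would be used.

Step 1
Reactants: 1 3-bromo-4,5-dihydroxybenzaldehyde; 2 tert-butyldimethylsilyl chloride
Product: 3 3-bromo-4,5-bis(tert-butyldimethylsilyloxy)benzaldehyde
Conditions: TBSCl (2.5 equiv), imidazole, DMF, rt
Reagents that add atoms: tert-butyldimethylsilyl chloride 2, CC(C)(C)[Si](C)(C)Cl
Why: Imidazole-promoted silylation of both catechol hydroxyls should proceed normally, and the silyl ethers are chosen because they tolerate every later step and leave together under fluoride.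

Step 2
Reactants: 3 3-bromo-4,5-bis(tert-butyldimethylsilyloxy)benzaldehyde; 4 allylboronic acid pinacol ester
Product: 6 (R)-1-[3-bromo-4,5-bis(tert-butyldimethylsilyloxy)phenyl]but-3-en-1-ol, via pinacol borate ester 5 (not isolated)
Conditions: (R)-TRIP [(R)-3,3'-bis(2,4,6-triisopropylphenyl)-1,1'-binaphthyl-2,2'-diyl hydrogen phosphate, 5 mol%], toluene, −30 °C; aqueous work-up
Reagents that add atoms: allylboronic acid pinacol ester 4, C=CCB1OC(C)(C)C(C)(C)O1
Why: Chiral phosphoric acid-catalysed allylboration passes through a closed chair transition state in which the acid activates the boronate, and the catalyst pocket should select the Re face of the aldehyde, setting the (R)-carbinol that becomes C2 after inversion in step 4.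

Step 3
Reactants: 7 2-bromoresorcinol; 2 tert-butyldimethylsilyl chloride
Product: 8 2-bromo-3-(tert-butyldimethylsilyloxy)phenol
Conditions: 7 (3 equiv), TBSCl (1 equiv), imidazole, CH2Cl2/DMF, 0 °C
Reagents that add atoms: tert-butyldimethylsilyl chloride 2, CC(C)(C)[Si](C)(C)Cl
Why: Statistical monosilylation of a symmetrical diol used in excess should give the monoether, and because the two hydroxyls are equivalent no regiochemical question arises.

Step 4
Reactants: 6 (R)-1-[3-bromo-4,5-bis(tert-butyldimethylsilyloxy)phenyl]but-3-en-1-ol; 8 2-bromo-3-(tert-butyldimethylsilyloxy)phenol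
Product: 9 (S)-1-[3-bromo-4,5-bis(tert-butyldimethylsilyloxy)phenyl]but-3-en-1-yl 2-bromo-3-(tert-butyldimethylsilyloxy)phenyl ether
Conditions: PPh3, DIAD (diisopropyl azodicarboxylate, added last), toluene, 0 °C → rt
Reagents that add atoms: 2-bromo-3-(tert-butyldimethylsilyloxy)phenol 8, Oc1cccc(O[Si](C)(C)C(C)(C)C)c1Br
Why: Mitsunobu etherification, in which the acidic ortho-bromophenol displaces the alkoxyphosphonium group by SN2 with inversion to give the (S)-ether, while the meta-bromine and the flanked para-silyloxy group of ring B should hold back ionisation of the benzylic carbon.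

Step 5
Reactants: 9 (S)-1-[3-bromo-4,5-bis(tert-butyldimethylsilyloxy)phenyl]but-3-en-1-yl 2-bromo-3-(tert-butyldimethylsilyloxy)phenyl ether
Product: 11 (S)-3-[2-bromo-3-(tert-butyldimethylsilyloxy)phenoxy]-3-[3-bromo-4,5-bis(tert-butyldimethylsilyloxy)phenyl]propanoic acid, via aldehyde 10 (not isolated)
Conditions: O3 (to consumption of 9), MeCN/H2O 9:1, 0 °C; then NaClO2 (aq.), 0 °C → rt; NaHSO3 quench
Reagents that add atoms: ozone, [O-][O+]=O; water, O; sodium chlorite, [Na+].[O-]Cl=O
Why: Ozonolysis in aqueous acetonitrile, where water traps the carbonyl oxide to release the aldehyde directly, followed by chlorite (Pinnick-type) oxidation in the same pot should give the acid, since the terminal alkene reacts with ozone far faster than the arenes and the stereocenter is not involved.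

Step 6
Reactants: 11 (S)-3-[2-bromo-3-(tert-butyldimethylsilyloxy)phenoxy]-3-[3-bromo-4,5-bis(tert-butyldimethylsilyloxy)phenyl]propanoic acid
Product: 13 (S)-8-bromo-2-[3-bromo-4,5-bis(tert-butyldimethylsilyloxy)phenyl]-7-(tert-butyldimethylsilyloxy)chroman-4-one, via acyl chloride 12 (not isolated)
Conditions: 1-chloro-N,N,2-trimethylprop-1-en-1-amine (Ghosez reagent), CH2Cl2, 0 °C; then SnCl4 (1.2 equiv), CH2Cl2, −78 → −40 °C; cold aq. NaHCO3
Reagents that add atoms: none
Why: The Ghosez reagent converts acid 11 into acyl chloride 12 without releasing HCl, and SnCl4 then generates an acylium-type electrophile that is attacked by C4a of ring A, after which loss of the C4a proton from the Wheland intermediate gives the aryl ketone. The closest known reaction type is the intramolecular Friedel–Crafts acylation of 3-aryloxypropanoyl chlorides to chroman-4-ones. Ring C, the only ring formed, closes in a 6-exo mode at the acyl carbon (exo-trig on the complexed chloride, exo-dig on the free acylium ion). No new stereocenter arises, and C2, set in steps 2 and 4, should be kept because the bromine meta to the benzylic carbon and the two flanked silyloxy groups of ring B disfavour ionisation of the C2–O1 bond at low temperature. The step needs site selectivity for C4a over C8 and over the ring B carbons: C8 is blocked by bromine, C4a is activated both ortho (O1) and para (C7 silyloxy), and attack by ring B would form a strained five-membered indanone on a less activated ring. It also needs the silyl ethers to survive, which the HCl-free chloride formation and the short exposure to SnCl4 below −40 °C should allow.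

Step 7
Reactants: 13 (S)-8-bromo-2-[3-bromo-4,5-bis(tert-butyldimethylsilyloxy)phenyl]-7-(tert-butyldimethylsilyloxy)chroman-4-one; 14 tributyl(3-methylbut-2-en-1-yl)stannane
Product: 15 (S)-2-[3,4-bis(tert-butyldimethylsilyloxy)-5-(3-methylbut-2-en-1-yl)phenyl]-7-(tert-butyldimethylsilyloxy)-8-(3-methylbut-2-en-1-yl)chroman-4-one
Conditions: 14 (3 equiv), Pd(P(t-Bu)3)2 (zerovalent palladium, 10 mol%), toluene, 90 °C
Reagents that add atoms: tributyl(3-methylbut-2-en-1-yl)stannane 14, CCCC[Sn](CCCC)(CCCC)CC=C(C)C
Why: Double Migita–Kosugi–Stille coupling, in which the bulky electron-rich phosphine should allow oxidative addition even at the flanked C8–Br bond and the allyl-palladium intermediate reductively eliminates at its less substituted terminus to give linear prenyl groups, all under neutral conditions that leave C2 and the silyl ethers alone.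

Step 8
Reactants: 15 (S)-2-[3,4-bis(tert-butyldimethylsilyloxy)-5-(3-methylbut-2-en-1-yl)phenyl]-7-(tert-butyldimethylsilyloxy)-8-(3-methylbut-2-en-1-yl)chroman-4-one
Product: 16 (2S)-2-[3,4-dihydroxy-5-(3-methylbut-2-en-1-yl)phenyl]-7-hydroxy-8-(3-methylbut-2-en-1-yl)chroman-4-one (CNP0315050.1)
Conditions: HF·pyridine, pyridine, THF, 0 °C → rt, under argon
Reagents that add atoms: none
Why: Fluoride-mediated cleavage of the three aryl silyl ethers under buffered, weakly acidic conditions should free the phenols without forming the phenoxides that would open the flavanone to its chalcone and racemise C2, and without protonating the prenyl groups.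

Compound list
1 | 3-bromo-4,5-dihydroxybenzaldehyde | O=Cc1cc(O)c(O)c(Br)c1 | starting material
2 | tert-butyldimethylsilyl chloride | CC(C)(C)[Si](C)(C)Cl | starting material
3 | 3-bromo-4,5-bis(tert-butyldimethylsilyloxy)benzaldehyde | O=Cc1cc(O[Si](C)(C)C(C)(C)C)c(O[Si](C)(C)C(C)(C)C)c(Br)c1 | intermediate
4 | allylboronic acid pinacol ester | C=CCB1OC(C)(C)C(C)(C)O1 | starting material
5 | (R)-2-{1-[3-bromo-4,5-bis(tert-butyldimethylsilyloxy)phenyl]but-3-en-1-yloxy}-4,4,5,5-tetramethyl-1,3,2-dioxaborolane | C=CC[C@@H](OB1OC(C)(C)C(C)(C)O1)c1cc(Br)c(O[Si](C)(C)C(C)(C)C)c(O[Si](C)(C)C(C)(C)C)c1 | intermediate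
6 | (R)-1-[3-bromo-4,5-bis(tert-butyldimethylsilyloxy)phenyl]but-3-en-1-ol | C=CC[C@@H](O)c1cc(Br)c(O[Si](C)(C)C(C)(C)C)c(O[Si](C)(C)C(C)(C)C)c1 | intermediate
7 | 2-bromoresorcinol (2-bromobenzene-1,3-diol) | Oc1cccc(O)c1Br | starting material
8 | 2-bromo-3-(tert-butyldimethylsilyloxy)phenol | Oc1cccc(O[Si](C)(C)C(C)(C)C)c1Br | intermediate
9 | (S)-1-[3-bromo-4,5-bis(tert-butyldimethylsilyloxy)phenyl]but-3-en-1-yl 2-bromo-3-(tert-butyldimethylsilyloxy)phenyl ether | C=CC[C@H](Oc1cccc(O[Si](C)(C)C(C)(C)C)c1Br)c1cc(Br)c(O[Si](C)(C)C(C)(C)C)c(O[Si](C)(C)C(C)(C)C)c1 | intermediate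
10 | (S)-3-[2-bromo-3-(tert-butyldimethylsilyloxy)phenoxy]-3-[3-bromo-4,5-bis(tert-butyldimethylsilyloxy)phenyl]propanal | O=CC[C@H](Oc1cccc(O[Si](C)(C)C(C)(C)C)c1Br)c1cc(Br)c(O[Si](C)(C)C(C)(C)C)c(O[Si](C)(C)C(C)(C)C)c1 | intermediate
11 | (S)-3-[2-bromo-3-(tert-butyldimethylsilyloxy)phenoxy]-3-[3-bromo-4,5-bis(tert-butyldimethylsilyloxy)phenyl]propanoic acid | OC(=O)C[C@H](Oc1cccc(O[Si](C)(C)C(C)(C)C)c1Br)c1cc(Br)c(O[Si](C)(C)C(C)(C)C)c(O[Si](C)(C)C(C)(C)C)c1 | intermediate
12 | (S)-3-[2-bromo-3-(tert-butyldimethylsilyloxy)phenoxy]-3-[3-bromo-4,5-bis(tert-butyldimethylsilyloxy)phenyl]propanoyl chloride | ClC(=O)C[C@H](Oc1cccc(O[Si](C)(C)C(C)(C)C)c1Br)c1cc(Br)c(O[Si](C)(C)C(C)(C)C)c(O[Si](C)(C)C(C)(C)C)c1 | intermediate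
13 | (S)-8-bromo-2-[3-bromo-4,5-bis(tert-butyldimethylsilyloxy)phenyl]-7-(tert-butyldimethylsilyloxy)chroman-4-one | O=C1C[C@@H](c2cc(Br)c(O[Si](C)(C)C(C)(C)C)c(O[Si](C)(C)C(C)(C)C)c2)Oc2c(Br)c(O[Si](C)(C)C(C)(C)C)ccc21 | intermediate
14 | tributyl(3-methylbut-2-en-1-yl)stannane | CCCC[Sn](CCCC)(CCCC)CC=C(C)C | starting material
15 | (S)-2-[3,4-bis(tert-butyldimethylsilyloxy)-5-(3-methylbut-2-en-1-yl)phenyl]-7-(tert-butyldimethylsilyloxy)-8-(3-methylbut-2-en-1-yl)chroman-4-one | O=C1C[C@@H](c2cc(CC=C(C)C)c(O[Si](C)(C)C(C)(C)C)c(O[Si](C)(C)C(C)(C)C)c2)Oc2c(CC=C(C)C)c(O[Si](C)(C)C(C)(C)C)ccc21 | intermediate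
16 | (2S)-2-[3,4-dihydroxy-5-(3-methylbut-2-en-1-yl)phenyl]-7-hydroxy-8-(3-methylbut-2-en-1-yl)chroman-4-one (CNP0315050.1) | CC(C)=CCc1cc([C@@H]2CC(=O)c3ccc(O)c(CC=C(C)C)c3O2)cc(O)c1O | target

Total step count: 8. Longest linear sequence: 7 steps (steps 1, 2, 4, 5, 6, 7 and 8, from 3-bromo-4,5-dihydroxybenzaldehyde); step 3 prepares the ring A partner separately.

Steps most likely to fail

Step 6 (key step). The danger is Lewis-acid ionisation of the C2–O1 benzylic ether or β-elimination of the phenol from the activated acyl species, either of which erodes the configuration at C2; closure onto ring B and loss of silyl groups are lesser risks. The fallback sets out from acid 11. Amide coupling with dimethylamine hydrochloride (EDC·HCl, HOBt, i-Pr2NEt, CH2Cl2) would give the (S)-N,N-dimethylamide F1. Electrophilic amide activation with Tf2O and 2-fluoropyridine (CH2Cl2, −78 → 0 °C) would then close ring C at C4a in a Vilsmeier-type substitution to the cyclic iminium triflate F2, whose hydrolysis with aqueous NaHCO3 returns to the route at 13. This path uses no Lewis acid and keeps the medium buffered.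

Step 7. Oxidative addition at the doubly flanked C8–Br bond may stall after the first coupling, protodebromination may compete, or the prenyl group may be transferred through its tertiary carbon. The fallback sets out from 13. A double Stille allylation with allyltributylstannane (Pd(PPh3)4, toluene, 100 °C), which transfers a smaller and regiochemically unambiguous group, would give the 8,3'-diallyl flavanone F3. Double olefin cross-metathesis with 2-methylbut-2-ene (second-generation Grubbs catalyst, CH2Cl2, 40 °C) would then convert both allyl groups into prenyl groups and return to the route at 15.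

Step 4. Partial SN1 substitution at the benzylic carbinol would erode the enantiomeric purity, and E2 elimination to the aryl diene or slow reaction of the ortho-bromophenol would cost material. The fallback sets out from aldehyde 3 and forms the C2–O1 bond on a strained ring instead. A [2+2] cycloaddition with ketene (from acetyl chloride and i-Pr2NEt), catalysed by an O-trimethylsilyl cinchona alkaloid (quinine- or quinidine-derived, chosen for the R sense) with LiClO4 in CH2Cl2/Et2O at −78 °C, would give the (R)-β-lactone F4. SN2 opening at its benzylic C4 by the sodium phenoxide of 8 (NaH, DMF, 0 °C → rt), with inversion and release of ring strain, would return to the route at acid 11 and bypass steps 2, 4 and 5.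

Further compounds
F1 | step 6 | (S)-3-[2-bromo-3-(tert-butyldimethylsilyloxy)phenoxy]-3-[3-bromo-4,5-bis(tert-butyldimethylsilyloxy)phenyl]-N,N-dimethylpropanamide | CN(C)C(=O)C[C@H](Oc1cccc(O[Si](C)(C)C(C)(C)C)c1Br)c1cc(Br)c(O[Si](C)(C)C(C)(C)C)c(O[Si](C)(C)C(C)(C)C)c1
F2 | step 6 | (S)-N-{8-bromo-2-[3-bromo-4,5-bis(tert-butyldimethylsilyloxy)phenyl]-7-(tert-butyldimethylsilyloxy)chroman-4-ylidene}-N-methylmethanaminium trifluoromethanesulfonate | C[N+](C)=C1C[C@@H](c2cc(Br)c(O[Si](C)(C)C(C)(C)C)c(O[Si](C)(C)C(C)(C)C)c2)Oc2c(Br)c(O[Si](C)(C)C(C)(C)C)ccc21.[O-]S(=O)(=O)C(F)(F)F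
F3 | step 7 | (S)-8-allyl-2-[3-allyl-4,5-bis(tert-butyldimethylsilyloxy)phenyl]-7-(tert-butyldimethylsilyloxy)chroman-4-one | O=C1C[C@@H](c2cc(CC=C)c(O[Si](C)(C)C(C)(C)C)c(O[Si](C)(C)C(C)(C)C)c2)Oc2c(CC=C)c(O[Si](C)(C)C(C)(C)C)ccc21
F4 | step 4 | (R)-4-[3-bromo-4,5-bis(tert-butyldimethylsilyloxy)phenyl]oxetan-2-one | O=C1C[C@@H](O1)c2cc(Br)c(O[Si](C)(C)C(C)(C)C)c(O[Si](C)(C)C(C)(C)C)c2
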